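**Plan**
- Enabling feature: in the 2,3-dihydroxybenzoate ring (ester on ring C1, hydroxyls on C2 and C3) the seven carbons and four oxygens are those of a 3-(furan-2-yl)-3-oxopropanoate, of which it is an isomer. The CH2 becomes ring C1, the ketone carbon ring C2, and furan C2–C5 become ring C3–C6.
- Retrosynthesis: ring bond C1–C6 is cut first (retro-aldol, with the C3 oxygen closing back onto C6 as the furan). The alkyl O–acyl bond is cut next (ester exchange), then chain bond C16–C17 of the alcohol.
- Forward: the C22 chain is joined first by a copper-catalysed sp3–sp3 coupling and is then exchanged onto ethyl 2-furoylacetate. The benzene ring, the only ring made, arises last from the furan by acid-mediated opening and aldol reclosure.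
- Stereochemistry: none to set; the target has no stereocentre and no stereogenic double bond.

Key step: step 3

Remark: Gentiside A is achiral (C20 carries two identical methyl groups), so the "single enantiomer" is the compound itself and no stereocontrol is needed.

**Step 1**
Reactants: 1 1-bromo-4-methylpentane; 2 16-bromohexadecan-1-ol
Product: 4 20-methylhenicosan-1-ol, via 4-methylpentylmagnesium bromide 3 (not isolated)
Conditions: 1 (3 equiv), Mg, THF, 45 °C; then 2, Li2CuCl4 (3 mol %), THF, −20 °C → rt; aq NH4Cl
Reagents that add atoms: none
Why: Kochi-type copper-catalysed cross-coupling of a primary alkyl Grignard reagent with a primary alkyl bromide, in which the first equivalent of 3 only converts the hydroxyl of 2 into an inert magnesium alkoxide, so the C16–C17 bond should form without a protecting group.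

**Step 2**
Reactants: 4 20-methylhenicosan-1-ol; 5 ethyl 3-(furan-2-yl)-3-oxopropanoate
Product: 6 20-methylhenicosyl 3-(furan-2-yl)-3-oxopropanoate
Conditions: 5 (1.5 equiv), DMAP (0.3 equiv), toluene, reflux, EtOH–toluene distilled off
Reagents that add atoms: none
Why: DMAP-catalysed transesterification of a β-keto ester (acylketene-type pathway open only to enolisable β-keto esters) is much easier than ordinary ester exchange, and removal of ethanol should drive it to the primary alcohol 4 while furan and ketone stay untouched.

**Step 3**
Reactants: 6 20-methylhenicosyl 3-(furan-2-yl)-3-oxopropanoate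
Product: 9 Gentiside A (20-methylhenicosyl 2,3-dihydroxybenzoate), via open-chain trioxoheptanoate 7 (not isolated), via cyclic aldol adduct 8 (not isolated)
Conditions: TfOH (0.5 equiv), H2O (2 equiv), HFIP–ClCH2CH2Cl 1:1 (0.02 M), 80 °C, sealed tube, Ar; degassed pH 6 buffer; SiO2 under Ar
Reagents that add atoms: none
Why: Proposed new method: O-protonation of the acyl carbonyl makes furan C5 the terminus of a vinylogous oxocarbenium ion, water adds there and the cyclic hemiacetal opens in an unfavourable but reversible pre-equilibrium to the 1,2-diketo aldehyde 7 (furan C2 becomes the C4 ketone, furan C5 the aldehyde C7); the closest known reaction type is the hydrolytic ring opening–intramolecular aldol recyclisation that turns 5-hydroxymethylfurfural into 1,2,4-benzenetriol and masked 2-acylfuran hydrates (2-acyl-2,5-dialkoxytetrahydrofurans) into catechols. The enol of the β-keto ester, already present and far more nucleophilic than the methyl ketone of those precedents, then attacks the aldehyde through C2 of 7 in a 6-(enolendo)-exo-trig aldol that forms the arene C1–C6 bond and closes the only ring, giving 8. Loss of water from 8 and two enolisations (one of them vinylogous) lead to the aromatic catechol, which pulls the pre-equilibrium forward, returns the water used in the opening and makes the overall change a net isomerisation. No stereocentre is created in 9, and the two transient centres of 8 disappear on aromatisation. The step needs furan hydration to win over ester hydrolysis followed by decarboxylation, over Paal–Knorr reclosure and over intermolecular condensation of the aldehyde; a substoichiometric superacid, only two equivalents of water, a non-nucleophilic medium of low basicity, high dilution and a doubly activated methylene held six atoms from the aldehyde are meant to secure this.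

**Compound list**
1 | 1-bromo-4-methylpentane | CC(C)CCCBr | starting material
2 | 16-bromohexadecan-1-ol | OCCCCCCCCCCCCCCCCBr | starting material
3 | 4-methylpentylmagnesium bromide | CC(C)CCC[Mg]Br | intermediate
4 | 20-methylhenicosan-1-ol | CC(C)CCCCCCCCCCCCCCCCCCCO | intermediate
5 | ethyl 3-(furan-2-yl)-3-oxopropanoate | CCOC(=O)CC(=O)c1ccco1 | starting material
6 | 20-methylhenicosyl 3-(furan-2-yl)-3-oxopropanoate | CC(C)CCCCCCCCCCCCCCCCCCCOC(=O)CC(=O)c1ccco1 | intermediate
7 | 20-methylhenicosyl 3,4,7-trioxoheptanoate | CC(C)CCCCCCCCCCCCCCCCCCCOC(=O)CC(=O)C(=O)CCC=O | intermediate
8 | 20-methylhenicosyl 6-hydroxy-2,3-dioxocyclohexane-1-carboxylate (transient, configuration undefined) | CC(C)CCCCCCCCCCCCCCCCCCCOC(=O)C1C(O)CCC(=O)C1=O | intermediate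
9 | Gentiside A (20-methylhenicosyl 2,3-dihydroxybenzoate) | CC(C)CCCCCCCCCCCCCCCCCCCOC(=O)c1cccc(O)c1O | target

**Step count**
Total: 3 steps (formation of the Grignard reagent is part of step 1). Longest linear sequence: 3 steps (2 → 4 → 6 → 9).

**Steps most likely to fail**

Step 3. The acyl-deactivated furan may resist hydration, so that ester hydrolysis with decarboxylation, oligomerisation of the transient aldehyde or air oxidation of the catechol take over. The fallback uses known chemistry, sets out from 4 and returns at 9, and gives up the de novo arene construction for a preformed ring. Steglich esterification of 4 with commercial 2,3-bis(benzyloxy)benzoic acid (EDC·HCl, DMAP, CH2Cl2, rt) should give 20-methylhenicosyl 2,3-bis(benzyloxy)benzoate F1. Hydrogenolysis of both benzyl ethers (H2, Pd/C, EtOAc–THF, rt) would then release 9.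

Step 1. Wurtz-type homocoupling, reduction or elimination of the bromide, or precipitation of the magnesium alkoxide of 2 may stall the cross-coupling. The fallback sets out from 2 and returns at 4, replacing the sp3–sp3 coupling by olefination and hydrogenation. Heating 2 with PPh3 (MeCN, reflux) should give (16-hydroxyhexadecyl)triphenylphosphonium bromide F2. Double deprotonation (NaHMDS, 2.1 equiv, THF, −78 °C) and Wittig reaction with commercial 4-methylpentanal would give (Z)-20-methylhenicos-16-en-1-ol F3. Hydrogenation (H2, Pd/C, EtOAc) would saturate the alkene to 4; the alkene geometry is irrelevant.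

Step 2. The ester exchange may stop short of completion, the furoylacetate may self-condense through acylketene dimerisation on long heating, and unreacted long-chain alcohol may co-elute with the product. The fallback sets out from 4 and returns at 6, building the β-keto ester by the acyl Meldrum's acid route instead. Acylation of Meldrum's acid with 2-furoyl chloride (pyridine, CH2Cl2, 0 °C → rt) should give 5-[furan-2-yl(hydroxy)methylidene]-2,2-dimethyl-1,3-dioxane-4,6-dione F4. Heating F4 with 4 in toluene at reflux would deliver 6 by alcoholysis with loss of the acetonide and decarboxylation.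

**Further compounds**
F1 | step 3 | 20-methylhenicosyl 2,3-bis(benzyloxy)benzoate | CC(C)CCCCCCCCCCCCCCCCCCCOC(=O)c1cccc(OCc2ccccc2)c1OCc1ccccc1
F2 | step 1 | (16-hydroxyhexadecyl)triphenylphosphonium bromide | OCCCCCCCCCCCCCCCC[P+](c1ccccc1)(c1ccccc1)c1ccccc1.[Br-]
F3 | step 1 | (Z)-20-methylhenicos-16-en-1-ol | CC(C)CC/C=C\CCCCCCCCCCCCCCCO
F4 | step 2 | 5-[furan-2-yl(hydroxy)methylidene]-2,2-dimethyl-1,3-dioxane-4,6-dione | CC1(C)OC(=O)C(=C(O)c2ccco2)C(=O)O1
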